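The dioxane ring (numbering: O1, C2 with the aryl group, C3 with CH2OH, O4, C4a, C5 with OMe, C7 with the propenol chain, C8a) is cut at C2–C3 and at O1–C8a. C2 with O1 is then an aromatic aldehyde, and C3, raised to the acyl level, is the acidic carbon of a 2-bromo-6-methoxyphenoxyacetyl imide. In one flask an auxiliary-controlled anti-aldol addition joins the halves and sets C2 and C3, and palladium-catalysed etherification of the new carbinol oxygen onto bromine-bearing C8a closes the ring with both centres untouched. It exploits the benzylic carbinol C2 next to C3 and the ortho-dioxygenated C4a–C8a edge of the benzo ring.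

Key step: step 4

Remark: CIP analysis of the target gives S at C2 and R at C3, so the aryl and hydroxymethyl groups are cis. This corresponds to the erythro (anti) aldol array.
Assumption: (4R)-4-benzyl-3-(chloroacetyl)-1,3-oxazolidin-2-one (4) is taken as a catalogue compound.

Step 1
Reactants: 1 5-bromovanillin (3-bromo-4-hydroxy-5-methoxybenzaldehyde); 2 monomethyl malonate (3-methoxy-3-oxopropanoic acid)
Product: 3 methyl (E)-3-(3-bromo-4-hydroxy-5-methoxyphenyl)prop-2-enoate
Conditions: pyridine, piperidine (cat.), 90 °C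
Reagents that add atoms: none
Why: Knoevenagel–Doebner condensation with a malonic half-ester should give the (E)-cinnamate directly by decarboxylative elimination, and the free phenol is tolerated.

Step 2
Reactants: 3 methyl (E)-3-(3-bromo-4-hydroxy-5-methoxyphenyl)prop-2-enoate; 4 (4R)-4-benzyl-3-(chloroacetyl)-1,3-oxazolidin-2-one
Product: 5 methyl (E)-3-[3-bromo-5-methoxy-4-[2-oxo-2-[(4R)-4-benzyl-2-oxo-1,3-oxazolidin-3-yl]ethoxy]phenyl]prop-2-enoate
Conditions: K2CO3, NaI (cat.), acetone, 50 °C
Reagents that add atoms: none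
Why: Williamson ether synthesis, in which the acidic phenoxide of 3 should displace the activated alpha-halide of 4 (iodide-catalysed SN2) and so install the glycolyl imide with its stereodirecting (R)-benzyl group in one step.

Step 3
Reactants: 6 3,4-dihydroxy-5-methoxybenzaldehyde
Product: 7 3,4-bis(tert-butyldimethylsilyloxy)-5-methoxybenzaldehyde
Conditions: TBSCl, imidazole, DMF, 23 °C
Reagents that add atoms: tert-butyldimethylsilyl chloride, CC(C)(C)[Si](C)(C)Cl
Why: Imidazole-promoted silylation of the catechol should give aryl silyl ethers that tolerate the aldol, the carbonate base and the hydride steps and are removed by fluoride at the end.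

Step 4
Reactants: 5 methyl (E)-3-[3-bromo-5-methoxy-4-[2-oxo-2-[(4R)-4-benzyl-2-oxo-1,3-oxazolidin-3-yl]ethoxy]phenyl]prop-2-enoate; 7 3,4-bis(tert-butyldimethylsilyloxy)-5-methoxybenzaldehyde
Product: 10 methyl (E)-3-[(2S,3S)-3-[(4R)-4-benzyl-2-oxo-1,3-oxazolidine-3-carbonyl]-2-[3,4-bis(tert-butyldimethylsilyloxy)-5-methoxyphenyl]-5-methoxy-2,3-dihydro-1,4-benzodioxin-7-yl]prop-2-enoate, via trimethylsilyl-protected anti-aldol adduct 8 (not isolated), via free anti-aldol adduct 9 (not isolated)
Conditions: MgCl2 (20 mol%), Et3N, Me3SiCl, EtOAc, 23 °C; then MeOH, AcOH, 23 °C, evaporate; then Pd(OAc)2 (5 mol%), 2-(di-tert-butylphosphino)-1,1'-binaphthyl (6 mol%), Cs2CO3, toluene, 60 °C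
Reagents that add atoms: none
Why: MgCl2/Et3N should soft-enolise 5 to the chelated (Z)-magnesium enolate, which adds to 7 and is trapped by Me3SiCl as 8 (magnesium-halide-catalysed direct anti-aldol addition of N-acyloxazolidinones to aromatic aldehydes); after methanolysis to 9, zerovalent palladium formed from Pd(OAc)2 and the phosphine inserts into the C–Br bond, the carbinol binds and is deprotonated by Cs2CO3, and C–O reductive elimination follows (Buchwald-type intramolecular etherification, known for 1,4-benzodioxanes). The dioxane ring is closed at O1–C8a as a six-membered ring by reductive elimination from a seven-membered palladacycle, the only mode open to the tether because arylation at C3 would need a four-membered ring. C3 (the former glycolyl carbon) is set by the (R)-benzyl group of the auxiliary, which blocks one face of the chelated enolate, and C2 (the former aldehyde carbon) is set relative to C3 by the boat-like transition state that leads to the anti adduct, (2S,3S) in the chain numbering of 9, which is the erythro array that the cis ring requires. The step needs anti over syn selectivity, which rests on the (Z)-enolate geometry and the auxiliary, and it needs the ring closure to leave both centres alone, which is secured because the aryl C–O coupling touches neither of them and allylic 1,3-strain in the imide keeps the C3–H bond out of alignment for enolisation. Which oxygen ends on which carbon is not a selectivity question, since O4 is already bonded to C3 in 5 and the bromine marks C8a.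

Step 5
Reactants: 10 methyl (E)-3-[(2S,3S)-3-[(4R)-4-benzyl-2-oxo-1,3-oxazolidine-3-carbonyl]-2-[3,4-bis(tert-butyldimethylsilyloxy)-5-methoxyphenyl]-5-methoxy-2,3-dihydro-1,4-benzodioxin-7-yl]prop-2-enoate
Product: 12 (E)-3-[(2S,3R)-2-[3,4-bis(tert-butyldimethylsilyloxy)-5-methoxyphenyl]-3-(hydroxymethyl)-5-methoxy-2,3-dihydro-1,4-benzodioxin-7-yl]prop-2-en-1-ol, via hydroxymethyl enoate 11 (not isolated)
Conditions: LiBH4, MeOH (1.5 equiv), THF, 0 °C; then i-Bu2AlH (toluene), −78 → −20 °C; Rochelle salt work-up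
Reagents that add atoms: none
Why: LiBH4 should attack the exocyclic imide carbonyl selectively (reductive cleavage of N-acyloxazolidinones to primary alcohols, releasing the auxiliary), and i-Bu2AlH should then reduce the enoate 1,2 to the allylic alcohol, with neither stereocentre involved (the descriptor at C3 changes from S to R only because the CIP ranking changes).

Step 6
Reactants: 12 (E)-3-[(2S,3R)-2-[3,4-bis(tert-butyldimethylsilyloxy)-5-methoxyphenyl]-3-(hydroxymethyl)-5-methoxy-2,3-dihydro-1,4-benzodioxin-7-yl]prop-2-en-1-ol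
Product: 13 5-[(2S,3R)-3-(hydroxymethyl)-7-[(E)-3-hydroxyprop-1-enyl]-5-methoxy-2,3-dihydro-1,4-benzodioxin-2-yl]-3-methoxybenzene-1,2-diol
Conditions: Bu4NF, AcOH, THF, 0 °C, argon
Reagents that add atoms: none
Why: Fluoride should cleave both aryl silyl ethers, and the acetic acid buffer keeps the catechol protonated, so that neither air oxidation nor base-induced opening of the benzylic ether through a quinone methide can scramble C2.

Compound list
1 | 5-bromovanillin (3-bromo-4-hydroxy-5-methoxybenzaldehyde) | COc1cc(C=O)cc(Br)c1O | starting material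
2 | monomethyl malonate (3-methoxy-3-oxopropanoic acid) | COC(=O)CC(=O)O | starting material
3 | methyl (E)-3-(3-bromo-4-hydroxy-5-methoxyphenyl)prop-2-enoate | COC(=O)/C=C/c1cc(Br)c(O)c(OC)c1 | intermediate
4 | (4R)-4-benzyl-3-(chloroacetyl)-1,3-oxazolidin-2-one | ClCC(=O)N1[C@H](Cc2ccccc2)COC1=O | starting material
5 | methyl (E)-3-[3-bromo-5-methoxy-4-[2-oxo-2-[(4R)-4-benzyl-2-oxo-1,3-oxazolidin-3-yl]ethoxy]phenyl]prop-2-enoate | COC(=O)/C=C/c1cc(Br)c(OCC(=O)N2[C@H](Cc3ccccc3)COC2=O)c(OC)c1 | intermediate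
6 | 3,4-dihydroxy-5-methoxybenzaldehyde | COc1cc(C=O)cc(O)c1O | starting material
7 | 3,4-bis(tert-butyldimethylsilyloxy)-5-methoxybenzaldehyde | COc1cc(C=O)cc(O[Si](C)(C)C(C)(C)C)c1O[Si](C)(C)C(C)(C)C | intermediate
8 | (4R)-4-benzyl-3-[(2S,3S)-2-[2-bromo-6-methoxy-4-[(E)-3-methoxy-3-oxoprop-1-enyl]phenoxy]-3-[3,4-bis(tert-butyldimethylsilyloxy)-5-methoxyphenyl]-3-(trimethylsilyloxy)propanoyl]-1,3-oxazolidin-2-one | O=C(N1[C@H](Cc2ccccc2)COC1=O)[C@@H](Oc1c(Br)cc(/C=C/C(=O)OC)cc1OC)[C@@H](O[Si](C)(C)C)c1cc(OC)c(O[Si](C)(C)C(C)(C)C)c(O[Si](C)(C)C(C)(C)C)c1 | intermediate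
9 | (4R)-4-benzyl-3-[(2S,3S)-2-[2-bromo-6-methoxy-4-[(E)-3-methoxy-3-oxoprop-1-enyl]phenoxy]-3-[3,4-bis(tert-butyldimethylsilyloxy)-5-methoxyphenyl]-3-hydroxypropanoyl]-1,3-oxazolidin-2-one | O=C(N1[C@H](Cc2ccccc2)COC1=O)[C@@H](Oc1c(Br)cc(/C=C/C(=O)OC)cc1OC)[C@@H](O)c1cc(OC)c(O[Si](C)(C)C(C)(C)C)c(O[Si](C)(C)C(C)(C)C)c1 | intermediate
10 | methyl (E)-3-[(2S,3S)-3-[(4R)-4-benzyl-2-oxo-1,3-oxazolidine-3-carbonyl]-2-[3,4-bis(tert-butyldimethylsilyloxy)-5-methoxyphenyl]-5-methoxy-2,3-dihydro-1,4-benzodioxin-7-yl]prop-2-enoate (cis) | COc1cc([C@@H]2Oc3cc(/C=C/C(=O)OC)cc(OC)c3O[C@@H]2C(=O)N2[C@H](Cc3ccccc3)COC2=O)cc(O[Si](C)(C)C(C)(C)C)c1O[Si](C)(C)C(C)(C)C | intermediate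
11 | methyl (E)-3-[(2S,3R)-2-[3,4-bis(tert-butyldimethylsilyloxy)-5-methoxyphenyl]-3-(hydroxymethyl)-5-methoxy-2,3-dihydro-1,4-benzodioxin-7-yl]prop-2-enoate | COc1cc([C@@H]2Oc3cc(/C=C/C(=O)OC)cc(OC)c3O[C@@H]2CO)cc(O[Si](C)(C)C(C)(C)C)c1O[Si](C)(C)C(C)(C)C | intermediate
12 | (E)-3-[(2S,3R)-2-[3,4-bis(tert-butyldimethylsilyloxy)-5-methoxyphenyl]-3-(hydroxymethyl)-5-methoxy-2,3-dihydro-1,4-benzodioxin-7-yl]prop-2-en-1-ol | COc1cc([C@@H]2Oc3cc(/C=C/CO)cc(OC)c3O[C@@H]2CO)cc(O[Si](C)(C)C(C)(C)C)c1O[Si](C)(C)C(C)(C)C | intermediate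
13 | 5-[(2S,3R)-3-(hydroxymethyl)-7-[(E)-3-hydroxyprop-1-enyl]-5-methoxy-2,3-dihydro-1,4-benzodioxin-2-yl]-3-methoxybenzene-1,2-diol (cis) | COc1cc([C@@H]2Oc3cc(/C=C/CO)cc(OC)c3O[C@@H]2CO)cc(O)c1O | target

Total step count: 6. Longest linear sequence: 5 steps (1 → 3 → 5 → 10 → 12 → 13); step 3 prepares the second fragment.

Steps most likely to fail

1. Step 4. The anti relationship may be lost in two ways. The magnesium aldol stage may be incompletely anti-selective (a competing chelate through the aryloxy oxygen), and a one-flask process cannot purge the syn isomer. Once base and heat are applied, retro-aldol cleavage, epimerisation alpha to the imide, attack of the alkoxide on the oxazolidinone carbonyl or beta-hydride elimination of the palladium alkoxide may follow. The fallback sets out from 9 and comes back to the route at 13; it closes the ring at the alcohol oxidation level, where no enolisable carbonyl and no retro-aldol path remain. The first stage is stopped after methanolysis, and 9 is isolated and freed from any syn isomer by chromatography. LiBH4/MeOH in THF at 0 °C should cleave the auxiliary to the bromo 1,3-diol F1. TBSCl/imidazole at 0 °C should silylate the primary hydroxyl selectively to the primary silyl ether F2. Pd(OAc)2, 2-(di-tert-butylphosphino)-1,1'-binaphthyl and Cs2CO3 in toluene at 60 °C should then give the silylated cis-benzodioxane enoate F3. i-Bu2AlH at −78 °C should give the tris-silylated allylic alcohol F4, and Bu4NF/AcOH should remove all three silyl groups to give 13.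

2. Step 2. Acyl transfer may compete with alkylation: the phenoxide may attack the exocyclic imide carbonyl of 4 and strip the auxiliary, or carbonate may degrade the imide while the hindered phenoxide reacts slowly. The fallback sets out from 3 and comes back at 5; it forms the ether bond with a robust ester and attaches the auxiliary last. Alkylation of 3 with tert-butyl bromoacetate (K2CO3, DMF) should give the tert-butyl aryloxyacetate F5. CF3CO2H in CH2Cl2 should free the aryloxyacetic acid F6. Activation as the pivalic mixed anhydride (pivaloyl chloride, Et3N, THF) and acylation of (R)-4-benzyl-1,3-oxazolidin-2-one in the presence of LiCl should give 5.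

3. Step 5. Borohydride may reduce the enoate in the conjugate sense, or hydride may attack the ring carbonyl of the oxazolidinone (endocyclic cleavage). The fallback sets out from 10 and comes back at 12; it removes the auxiliary without hydride, so that a single reagent then reduces two esters. MeOMgBr (from MeMgBr and MeOH) in MeOH/CH2Cl2 at 0 °C should exchange the auxiliary for methoxide to give the cis dimethyl diester F7. i-Bu2AlH in CH2Cl2 at −78 °C should then reduce both esters to give 12.

Further compounds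
F1 | step 4 | methyl (E)-3-[3-bromo-4-[[(1S,2R)-1-[3,4-bis(tert-butyldimethylsilyloxy)-5-methoxyphenyl]-1,3-dihydroxypropan-2-yl]oxy]-5-methoxyphenyl]prop-2-enoate (bromo 1,3-diol) | OC[C@@H](Oc1c(Br)cc(/C=C/C(=O)OC)cc1OC)[C@@H](O)c1cc(OC)c(O[Si](C)(C)C(C)(C)C)c(O[Si](C)(C)C(C)(C)C)c1
F2 | step 4 | methyl (E)-3-[3-bromo-4-[[(1S,2R)-1-[3,4-bis(tert-butyldimethylsilyloxy)-5-methoxyphenyl]-3-(tert-butyldimethylsilyloxy)-1-hydroxypropan-2-yl]oxy]-5-methoxyphenyl]prop-2-enoate (primary silyl ether) | CC(C)(C)[Si](C)(C)OC[C@@H](Oc1c(Br)cc(/C=C/C(=O)OC)cc1OC)[C@@H](O)c1cc(OC)c(O[Si](C)(C)C(C)(C)C)c(O[Si](C)(C)C(C)(C)C)c1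
F3 | step 4 | methyl (E)-3-[(2S,3R)-2-[3,4-bis(tert-butyldimethylsilyloxy)-5-methoxyphenyl]-3-[(tert-butyldimethylsilyloxy)methyl]-5-methoxy-2,3-dihydro-1,4-benzodioxin-7-yl]prop-2-enoate (silylated cis-benzodioxane enoate) | COc1cc([C@@H]2Oc3cc(/C=C/C(=O)OC)cc(OC)c3O[C@@H]2CO[Si](C)(C)C(C)(C)C)cc(O[Si](C)(C)C(C)(C)C)c1O[Si](C)(C)C(C)(C)C
F4 | step 4 | (E)-3-[(2S,3R)-2-[3,4-bis(tert-butyldimethylsilyloxy)-5-methoxyphenyl]-3-[(tert-butyldimethylsilyloxy)methyl]-5-methoxy-2,3-dihydro-1,4-benzodioxin-7-yl]prop-2-en-1-ol (tris-silylated allylic alcohol) | COc1cc([C@@H]2Oc3cc(/C=C/CO)cc(OC)c3O[C@@H]2CO[Si](C)(C)C(C)(C)C)cc(O[Si](C)(C)C(C)(C)C)c1O[Si](C)(C)C(C)(C)C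
F5 | step 2 | methyl (E)-3-[3-bromo-4-(2-tert-butoxy-2-oxoethoxy)-5-methoxyphenyl]prop-2-enoate (tert-butyl aryloxyacetate) | COC(=O)/C=C/c1cc(Br)c(OCC(=O)OC(C)(C)C)c(OC)c1
F6 | step 2 | 2-[2-bromo-6-methoxy-4-[(E)-3-methoxy-3-oxoprop-1-enyl]phenoxy]acetic acid (aryloxyacetic acid) | COC(=O)/C=C/c1cc(Br)c(OCC(=O)O)c(OC)c1
F7 | step 5 | methyl (2S,3S)-2-[3,4-bis(tert-butyldimethylsilyloxy)-5-methoxyphenyl]-5-methoxy-7-[(E)-3-methoxy-3-oxoprop-1-enyl]-2,3-dihydro-1,4-benzodioxine-3-carboxylate (cis dimethyl diester) | COc1cc([C@@H]2Oc3cc(/C=C/C(=O)OC)cc(OC)c3O[C@@H]2C(=O)OC)cc(O[Si](C)(C)C(C)(C)C)c1O[Si](C)(C)C(C)(C)C
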